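**Strategy.** The oxolane ring is disconnected at C2–C3. In aldehyde 4, C3 is a formyl carbon and C2 the β-carbon of an (E)-β-alkoxyvinyl sulfone carried by the C5 oxygen; SmI2 turns the aldehyde into a ketyl that closes the ring. The step exploits the C3 carbinol lying next to the O1-bearing C2 and the 1,3-relation of C2 and C5 across O1: one operation forms C2–C3 and sets C2 and C3 (2,5-cis, 2,3-trans) from the single purchased C5 stereocentre. The sulfonylmethyl arm is then converted into the (E,E)-dienyl Weinreb amide, and the isocoumarin is built last by lateral acylation of a chlorinated toluate and enol lactonization.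

Key step: step 3

Remark on the chemistry: oxolane atoms are numbered O1, C2 (dienyl-bearing), C3 (carbinol), C4, C5 (methyl-bearing) in all intermediates; chlorination of methyl orsellinate with SO2Cl2 is assumed to go to the ring carbon between the methyl group and the 4-hydroxyl.

**Step 1**
Reactants: 1 ethyl (3S)-3-hydroxybutanoate; 2 ethynyl 4-methylphenyl sulfone
Product: 3 ethyl (3S)-3-{[(E)-2-(4-methylbenzenesulfonyl)ethenyl]oxy}butanoate
Conditions: N-methylmorpholine, CH2Cl2, 0 °C to rt
Reagents that add atoms: none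
Why: Amine-mediated oxa-Michael addition of the secondary alcohol to the ethynyl sulfone should give the (E)-β-alkoxyvinyl sulfone under conditions too mild to dehydrate the β-hydroxy ester, leaving the C5 stereocentre untouched.

**Step 2**
Reactants: 3 ethyl (3S)-3-{[(E)-2-(4-methylbenzenesulfonyl)ethenyl]oxy}butanoate
Product: 4 (3S)-3-{[(E)-2-(4-methylbenzenesulfonyl)ethenyl]oxy}butanal
Conditions: i-Bu2AlH (1.1 equiv), CH2Cl2, −78 °C; MeOH, then aq. potassium sodium tartrate
Reagents that add atoms: none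
Why: Low-temperature half-reduction of the ester with i-Bu2AlH should stop at the aluminium hemiacetal, which releases the aldehyde only on work-up, while the vinyl sulfone is inert to the hydride at −78 °C.

**Step 3**
Reactants: 4 (3S)-3-{[(E)-2-(4-methylbenzenesulfonyl)ethenyl]oxy}butanal
Product: 5 (2S,3S,5S)-5-methyl-2-[(4-methylbenzenesulfonyl)methyl]oxolan-3-ol
Conditions: SmI2 (2.5 equiv), MeOH (4 equiv), THF, 0 °C
Reagents that add atoms: none
Why: Electron transfer from divalent samarium to the aldehyde gives a ketyl at C3 that adds to the β-carbon (C2) of the vinyl sulfone, and the resulting α-sulfonyl radical is reduced by a second SmI2 and protonated by MeOH before it can expel the ring oxygen. The closest known reaction type is the SmI2-induced reductive ketyl–olefin cyclization of aldehydes onto β-alkoxyacrylates and related β-alkoxyvinyl sulfur acceptors used to make 3-hydroxy oxacycles. The oxolane ring closes in the 5-exo-trig mode through a chair-like transition state. C2 is controlled by the C5 stereocentre: allylic strain holds the C5–H in the plane of the flat O–CH=CH–SO2 unit and the methyl group sits pseudo-equatorial, so the ketyl should attack the face that gives the 2,5-cis ring. C3 is controlled in the same transition state, where the bulky samarium-bound oxygen turns away from the carbon that becomes the sulfonylmethyl group, which should give the 2,3-trans alcohol. The step needs cyclization to outrun β-elimination of the alkoxy group and simple reduction of the aldehyde, which the polarised (E)-acceptor held five atoms away and the use of freshly made aldehyde should secure.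

**Step 4**
Reactants: 5 (2S,3S,5S)-5-methyl-2-[(4-methylbenzenesulfonyl)methyl]oxolan-3-ol
Product: 6 tert-butyl(dimethyl){[(2S,3S,5S)-5-methyl-2-[(4-methylbenzenesulfonyl)methyl]oxolan-3-yl]oxy}silane
Conditions: TBSCl, imidazole, DMF, rt
Reagents that add atoms: tert-butyldimethylsilyl chloride, CC(C)(C)[Si](C)(C)Cl
Why: Standard silylation of the secondary alcohol protects it from the carbanion steps that follow.

**Step 5**
Reactants: 6 tert-butyl(dimethyl){[(2S,3S,5S)-5-methyl-2-[(4-methylbenzenesulfonyl)methyl]oxolan-3-yl]oxy}silane; 7 ethyl (2E)-4-bromobut-2-enoate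
Product: 9 ethyl (2E,4E)-5-[(2R,3S,5S)-3-{[tert-butyl(dimethyl)silyl]oxy}-5-methyloxolan-2-yl]penta-2,4-dienoate, via alkylated sulfone 8 (not isolated)
Conditions: n-BuLi (1.05 equiv), THF, −78 °C; cannulate into 7 (1.5 equiv), THF, −78 °C; then DBU (3 equiv), −78 °C to rt
Reagents that add atoms: none
Why: Julia-type alkylation of the α-sulfonyl carbanion at the allylic bromide, followed by base-induced 1,2-elimination of the sulfinate using the γ-proton of the enoate, should give the thermodynamically favoured (E,E)-dienoate, with inverse addition at low temperature favouring SN2 over proton transfer and conjugate addition.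

**Step 6**
Reactants: 9 ethyl (2E,4E)-5-[(2R,3S,5S)-3-{[tert-butyl(dimethyl)silyl]oxy}-5-methyloxolan-2-yl]penta-2,4-dienoate
Product: 10 (2E,4E)-5-[(2R,3S,5S)-3-{[tert-butyl(dimethyl)silyl]oxy}-5-methyloxolan-2-yl]-N-methoxy-N-methylpenta-2,4-dienamide
Conditions: MeNH(OMe)·HCl (3 equiv), i-PrMgCl (6 equiv), THF, −20 °C to 0 °C
Reagents that add atoms: N,O-dimethylhydroxylamine hydrochloride, CNOC.Cl
Why: Aminolysis of the ester by the magnesium amide of N,O-dimethylhydroxylamine (Weinreb amide formation) is a standard transformation that should leave the diene geometry and the silyl ether untouched.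

**Step 7**
Reactants: 11 methyl 2,4-dihydroxy-6-methylbenzoate
Product: 12 methyl 3-chloro-4,6-dihydroxy-2-methylbenzoate
Conditions: SO2Cl2 (1.0 equiv), Et2O, 0 °C to rt
Reagents that add atoms: sulfuryl chloride, O=S(=O)(Cl)Cl
Why: Electrophilic aromatic chlorination of the resorcylate should occur para to the ester-chelated hydroxyl and ortho to the free hydroxyl, which is the ring carbon next to the methyl group.

**Step 8**
Reactants: 12 methyl 3-chloro-4,6-dihydroxy-2-methylbenzoate
Product: 13 methyl 3-chloro-4,6-bis(methoxymethoxy)-2-methylbenzoate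
Conditions: NaH (2.5 equiv), MOMCl (2.5 equiv), DMF, 0 °C to rt
Reagents that add atoms: chloromethyl methyl ether, COCCl
Why: Williamson-type alkylation of both phenoxides, including the hydrogen-bonded one next to the ester, gives the bis(methoxymethyl) ether needed for lateral metalation.

**Step 9**
Reactants: 13 methyl 3-chloro-4,6-bis(methoxymethoxy)-2-methylbenzoate; 10 (2E,4E)-5-[(2R,3S,5S)-3-{[tert-butyl(dimethyl)silyl]oxy}-5-methyloxolan-2-yl]-N-methoxy-N-methylpenta-2,4-dienamide
Product: 14 methyl 2-[(3E,5E)-6-[(2R,3S,5S)-3-{[tert-butyl(dimethyl)silyl]oxy}-5-methyloxolan-2-yl]-2-oxohexa-3,5-dien-1-yl]-3-chloro-4,6-bis(methoxymethoxy)benzoate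
Conditions: 13 (1.5 equiv), LiN(i-Pr)2 (1.6 equiv), THF, −78 °C; then 10 (1.0 equiv), −78 °C; aq. NH4Cl
Reagents that add atoms: none
Why: Lateral lithiation of the ortho-toluate gives a benzylic anion that should add 1,2 to the Weinreb amide, whose chelated tetrahedral adduct prevents over-addition, as is known for unsaturated Weinreb amides with chlorinated resorcylate toluates.

**Step 10**
Reactants: 14 methyl 2-[(3E,5E)-6-[(2R,3S,5S)-3-{[tert-butyl(dimethyl)silyl]oxy}-5-methyloxolan-2-yl]-2-oxohexa-3,5-dien-1-yl]-3-chloro-4,6-bis(methoxymethoxy)benzoate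
Product: 15 3-[(1E,3E)-4-[(2R,3S,5S)-3-{[tert-butyl(dimethyl)silyl]oxy}-5-methyloxolan-2-yl]buta-1,3-dien-1-yl]-5-chloro-6,8-bis(methoxymethoxy)-1H-isochromen-1-one
Conditions: DBU (1.5 equiv), toluene, 60 °C
Reagents that add atoms: none
Why: Enolization of the benzylic ketone toward the arene and 6-exo-trig O-acylation of the enolate by the neighbouring methyl ester (enol lactonization) should close the isocoumarin irreversibly with loss of methanol.

**Step 11**
Reactants: 15 3-[(1E,3E)-4-[(2R,3S,5S)-3-{[tert-butyl(dimethyl)silyl]oxy}-5-methyloxolan-2-yl]buta-1,3-dien-1-yl]-5-chloro-6,8-bis(methoxymethoxy)-1H-isochromen-1-one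
Product: 16 5-chloro-6,8-dihydroxy-3-[(1E,3E)-4-[(2R,3S,5S)-3-hydroxy-5-methyloxolan-2-yl]buta-1,3-dien-1-yl]-1H-isochromen-1-one
Conditions: HCl (1.25 M in MeOH), 0 °C to rt
Reagents that add atoms: none
Why: Acid-catalysed methanolysis should remove both aryl methoxymethyl ethers and the secondary silyl ether in one operation, under conditions too mild to ionise the secondary dienyl ether at C2 or open the enol lactone.

**Compound list**

1 | ethyl (3S)-3-hydroxybutanoate | CCOC(=O)C[C@H](C)O | starting material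
2 | ethynyl 4-methylphenyl sulfone | C#CS(=O)(=O)c1ccc(C)cc1 | starting material
3 | ethyl (3S)-3-{[(E)-2-(4-methylbenzenesulfonyl)ethenyl]oxy}butanoate | CCOC(=O)C[C@H](C)O/C=C/S(=O)(=O)c1ccc(C)cc1 | intermediate
4 | (3S)-3-{[(E)-2-(4-methylbenzenesulfonyl)ethenyl]oxy}butanal | O=CC[C@H](C)O/C=C/S(=O)(=O)c1ccc(C)cc1 | intermediate
5 | (2S,3S,5S)-5-methyl-2-[(4-methylbenzenesulfonyl)methyl]oxolan-3-ol | C[C@H]1C[C@H](O)[C@@H](CS(=O)(=O)c2ccc(C)cc2)O1 | intermediate
6 | tert-butyl(dimethyl){[(2S,3S,5S)-5-methyl-2-[(4-methylbenzenesulfonyl)methyl]oxolan-3-yl]oxy}silane | C[C@H]1C[C@H](O[Si](C)(C)C(C)(C)C)[C@@H](CS(=O)(=O)c2ccc(C)cc2)O1 | intermediate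
7 | ethyl (2E)-4-bromobut-2-enoate | CCOC(=O)/C=C/CBr | starting material
8 | ethyl (2E)-5-[(2S,3S,5S)-3-{[tert-butyl(dimethyl)silyl]oxy}-5-methyloxolan-2-yl]-5-(4-methylbenzenesulfonyl)pent-2-enoate (both epimers at the sulfonyl-bearing carbon) | C[C@H]1C[C@H](O[Si](C)(C)C(C)(C)C)[C@@H](C(C/C=C/C(=O)OCC)S(=O)(=O)c2ccc(C)cc2)O1 | intermediate (not isolated)
9 | ethyl (2E,4E)-5-[(2R,3S,5S)-3-{[tert-butyl(dimethyl)silyl]oxy}-5-methyloxolan-2-yl]penta-2,4-dienoate | C[C@H]1C[C@H](O[Si](C)(C)C(C)(C)C)[C@@H](/C=C/C=C/C(=O)OCC)O1 | intermediate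
10 | (2E,4E)-5-[(2R,3S,5S)-3-{[tert-butyl(dimethyl)silyl]oxy}-5-methyloxolan-2-yl]-N-methoxy-N-methylpenta-2,4-dienamide | C[C@H]1C[C@H](O[Si](C)(C)C(C)(C)C)[C@@H](/C=C/C=C/C(=O)N(C)OC)O1 | intermediate
11 | methyl 2,4-dihydroxy-6-methylbenzoate | COC(=O)c1c(C)cc(O)cc1O | starting material
12 | methyl 3-chloro-4,6-dihydroxy-2-methylbenzoate | COC(=O)c1c(C)c(Cl)c(O)cc1O | intermediate
13 | methyl 3-chloro-4,6-bis(methoxymethoxy)-2-methylbenzoate | COC(=O)c1c(C)c(Cl)c(OCOC)cc1OCOC | intermediate
14 | methyl 2-[(3E,5E)-6-[(2R,3S,5S)-3-{[tert-butyl(dimethyl)silyl]oxy}-5-methyloxolan-2-yl]-2-oxohexa-3,5-dien-1-yl]-3-chloro-4,6-bis(methoxymethoxy)benzoate | C[C@H]1C[C@H](O[Si](C)(C)C(C)(C)C)[C@@H](/C=C/C=C/C(=O)Cc2c(Cl)c(OCOC)cc(OCOC)c2C(=O)OC)O1 | intermediate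
15 | 3-[(1E,3E)-4-[(2R,3S,5S)-3-{[tert-butyl(dimethyl)silyl]oxy}-5-methyloxolan-2-yl]buta-1,3-dien-1-yl]-5-chloro-6,8-bis(methoxymethoxy)-1H-isochromen-1-one | C[C@H]1C[C@H](O[Si](C)(C)C(C)(C)C)[C@@H](/C=C/C=C/c2cc3c(Cl)c(OCOC)cc(OCOC)c3c(=O)o2)O1 | intermediate
16 | 5-chloro-6,8-dihydroxy-3-[(1E,3E)-4-[(2R,3S,5S)-3-hydroxy-5-methyloxolan-2-yl]buta-1,3-dien-1-yl]-1H-isochromen-1-one | C[C@H]1C[C@H](O)[C@@H](/C=C/C=C/c2cc3c(Cl)c(O)cc(O)c3c(=O)o2)O1 | target

**Step count.** Total: 11 steps. Longest linear sequence: 9 steps (steps 1–6, then 9–11); steps 7–8 make the aromatic fragment.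

**Steps most likely to fail**

Step 5. The sulfonyl carbanion may add in conjugate fashion to the bromoenoate and close a cyclopropane, proton transfer from the first-formed product may quench unreacted carbanion, or the carbanion may open the ring by β-elimination of O1. The fallback sets out from 6 and replaces carbon–carbon bond formation at the sulfone by olefination of an aldehyde. Oxidative desulfonylation of lithiated 6 (n-BuLi, THF, −78 °C; then Me3SiOOSiMe3) should give (2S,3S,5S)-3-{[tert-butyl(dimethyl)silyl]oxy}-5-methyloxolane-2-carbaldehyde F1. A vinylogous Horner–Wadsworth–Emmons reaction of F1 with triethyl (E)-4-phosphonobut-2-enoate (LiN(SiMe3)2, THF, −78 °C to 0 °C) should then return to the route at 9.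

Step 3. Facial control in the ketyl addition may be poor, or the β-alkoxy aldehyde may lose its alkoxy group or be reduced before it cyclizes. The fallback sets out from 3 and closes the same C2–C3 bond by an acyl radical, then corrects C3 by inversion.
- Saponification (LiOH, THF/H2O) gives (3S)-3-{[(E)-2-(4-methylbenzenesulfonyl)ethenyl]oxy}butanoic acid F2.
- PhSeSePh and PBu3 convert it into Se-phenyl (3S)-3-{[(E)-2-(4-methylbenzenesulfonyl)ethenyl]oxy}butaneselenoate F3.
- (Me3Si)3SiH with Et3B and air should give, by 5-exo acyl radical cyclization, (2S,5S)-5-methyl-2-[(4-methylbenzenesulfonyl)methyl]oxolan-3-one F4 with the 2,5-cis ring.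
- LiBH(s-Bu)3 (THF, −78 °C) should deliver hydride opposite to both substituents and give (2S,3R,5S)-5-methyl-2-[(4-methylbenzenesulfonyl)methyl]oxolan-3-ol F5.
- Mitsunobu inversion with 4-nitrobenzoic acid (PPh3, DIAD) gives (2S,3S,5S)-5-methyl-2-[(4-methylbenzenesulfonyl)methyl]oxolan-3-yl 4-nitrobenzoate F6.
- K2CO3 in MeOH then returns to the route at 5.

Step 9. The benzylic anion may add 1,4 or 1,6 to the dienamide, or may deprotonate it at the oxolane C2–H, instead of adding to the carbonyl. The fallback sets out from 10 and uses an aldehyde, which takes up the anion by 1,2-addition far faster. Reduction of 10 with i-Bu2AlH (THF, −78 °C) gives (2E,4E)-5-[(2R,3S,5S)-3-{[tert-butyl(dimethyl)silyl]oxy}-5-methyloxolan-2-yl]penta-2,4-dienal F7. Addition of lithiated 13 (LiN(i-Pr)2, THF, −78 °C, quench at −78 °C) should give methyl 3-chloro-2-[(3E,5E)-2-hydroxy-6-[(2R,3S,5S)-3-{[tert-butyl(dimethyl)silyl]oxy}-5-methyloxolan-2-yl]hexa-3,5-dien-1-yl]-4,6-bis(methoxymethoxy)benzoate F8 as a mixture of carbinol epimers. Oxidation with Dess–Martin periodinane (NaHCO3, CH2Cl2) returns to the route at 14.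

**Further compounds**

F1 | step 5 | (2S,3S,5S)-3-{[tert-butyl(dimethyl)silyl]oxy}-5-methyloxolane-2-carbaldehyde | C[C@H]1C[C@H](O[Si](C)(C)C(C)(C)C)[C@@H](C=O)O1
F2 | step 3 | (3S)-3-{[(E)-2-(4-methylbenzenesulfonyl)ethenyl]oxy}butanoic acid | OC(=O)C[C@H](C)O/C=C/S(=O)(=O)c1ccc(C)cc1
F3 | step 3 | Se-phenyl (3S)-3-{[(E)-2-(4-methylbenzenesulfonyl)ethenyl]oxy}butaneselenoate | O=C(C[C@H](C)O/C=C/S(=O)(=O)c1ccc(C)cc1)[Se]c1ccccc1
F4 | step 3 | (2S,5S)-5-methyl-2-[(4-methylbenzenesulfonyl)methyl]oxolan-3-one | C[C@H]1CC(=O)[C@@H](CS(=O)(=O)c2ccc(C)cc2)O1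
F5 | step 3 | (2S,3R,5S)-5-methyl-2-[(4-methylbenzenesulfonyl)methyl]oxolan-3-ol | C[C@H]1C[C@@H](O)[C@@H](CS(=O)(=O)c2ccc(C)cc2)O1
F6 | step 3 | (2S,3S,5S)-5-methyl-2-[(4-methylbenzenesulfonyl)methyl]oxolan-3-yl 4-nitrobenzoate | C[C@H]1C[C@H](OC(=O)c2ccc(cc2)[N+](=O)[O-])[C@@H](CS(=O)(=O)c3ccc(C)cc3)O1
F7 | step 9 | (2E,4E)-5-[(2R,3S,5S)-3-{[tert-butyl(dimethyl)silyl]oxy}-5-methyloxolan-2-yl]penta-2,4-dienal | C[C@H]1C[C@H](O[Si](C)(C)C(C)(C)C)[C@@H](/C=C/C=C/C=O)O1
F8 | step 9 | methyl 3-chloro-2-[(3E,5E)-2-hydroxy-6-[(2R,3S,5S)-3-{[tert-butyl(dimethyl)silyl]oxy}-5-methyloxolan-2-yl]hexa-3,5-dien-1-yl]-4,6-bis(methoxymethoxy)benzoate | C[C@H]1C[C@H](O[Si](C)(C)C(C)(C)C)[C@@H](/C=C/C=C/C(O)Cc2c(Cl)c(OCOC)cc(OCOC)c2C(=O)OC)O1
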